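The C8–C9 bond of the pentacosanoyl chain (C1 = ester carbonyl) is the disconnection on which everything rests. The key step exploits the fact that C2–C25 form an unbranched, saturated polymethylene chain whose only functional atom is the C1 carbonyl and which carries no ring, the phenyl ring lying beyond the ester oxygen. A crossed Kolbe electrolysis therefore forges C8–C9 in one operation from two cheap carboxylic acids, each giving up CO2: stearic acid supplies C9–C25 as a heptadecyl radical, methyl hydrogen azelate supplies C1–C8 as a 7-(methoxycarbonyl)heptyl radical. The precursor is simply a warm methanolic solution of these two acids. Saponification and esterification with 2-phenylethanol, kept away from the anode, finish the synthesis.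

Key step: step 3

Remark: chain atoms are numbered as in the acyl group of the target (C1 ester carbonyl, C25 terminal methyl); the target has no stereocentre and no double-bond geometry, so no structure needs a stereodescriptor.

Step 1
Reactants: 1 azelaic acid (nonanedioic acid)
Product: 2 dimethyl azelate (dimethyl nonanedioate)
Conditions: MeOH (solvent, large excess), H2SO4 (cat.), reflux; NaHCO3 wash; distillation under reduced pressure
Reagents that add atoms: methanol (CO)
Why: Fischer esterification in a large excess of methanol should drive both carboxyl groups of the saturated diacid to the diester, which has no other reactive site and is purified by distillation.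

Step 2
Reactants: 2 dimethyl azelate
Product: 4 methyl hydrogen azelate (9-methoxy-9-oxononanoic acid), via potassium methyl azelate 3 (not isolated)
Conditions: KOH (0.95 equiv) in MeOH added dropwise to 2 in MeOH, 20 °C, 16 h; evaporation; H2O, Et2O wash (recovers 2); 2 M HCl to pH 2, Et2O extraction; cold toluene, filtration from 1; distillation under reduced pressure; recovered 1 and 2 recycled
Reagents that add atoms: potassium hydroxide ([K+].[OH-])
Why: Partial saponification (base-mediated acyl–oxygen ester hydrolysis) with slightly less than one equivalent of hydroxide in methanol, where methoxide exchange at the methyl esters is degenerate, should stop mainly at the mono-carboxylate 3 once the hydroxide is used up, and the admixed neutral 2 and sparingly soluble diacid 1 are removed through their different acidity and solubility.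

Step 3
Reactants: 4 methyl hydrogen azelate; 5 stearic acid (octadecanoic acid)
Product: 6 methyl pentacosanoate
Conditions: 4 (2 equiv), 5 (1 equiv), NaOMe (0.05 equiv per CO2H), MeOH, 50–55 °C, smooth platinum foil anode and cathode, undivided cell, constant current ca. 0.2 A cm-2, periodic reversal of polarity, run until faintly alkaline; AcOH, evaporation, silica filtration (hexane removes the C34 alkane, hexane/EtOAc elutes 6 ahead of the C16 diester), crystallisation from acetone
Reagents that add atoms: none
Why: In weakly acidic methanol the carboxylates of 4 and 5 crowd the platinum anode, where each is oxidised by one electron to an acyloxy radical that sheds CO2 at once, giving the 7-(methoxycarbonyl)heptyl radical from 4 and the heptadecyl radical from 5. The high radical density at the electrode makes radical–radical combination the dominant fate, and the mixed combination creates the C8–C9 sigma bond of the C25 chain, while the cathode discharges the two carboxyl protons as hydrogen and regenerates methoxide. The closest known reaction type is the crossed Kolbe electrolysis of a fatty acid with an alkyl hydrogen alpha,omega-dicarboxylate, a standard chain extension of long-chain esters. No ring is closed and no stereocentre is created. The step needs hetero- over homo-coupling, which is only statistical and is pushed towards 6 (based on 5) by the twofold excess of 4, and one-electron over two-electron oxidation, which is secured by the unsubstituted alpha-CH2 groups of both acids (primary radicals that resist oxidation to cations), smooth platinum, high current density and the low degree of neutralisation. The distal methyl ester of 4 is not oxidised and is not cleaved, because the medium stays on the acid side until the end point and no arene is yet present to compete at the anode.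

Step 4
Reactants: 6 methyl pentacosanoate
Product: 8 pentacosanoic acid, via potassium pentacosanoate 7 (not isolated)
Conditions: KOH (3 equiv), EtOH/H2O 9:1, reflux; then 2 M HCl, 70 °C, to pH 1; filtration; recrystallisation from acetone
Reagents that add atoms: potassium hydroxide ([K+].[OH-])
Why: Saponification (base-mediated acyl–oxygen ester hydrolysis) is made irreversible by formation of the carboxylate 7, the saturated chain offers no competing site, and acidification of the hot soap solution should release the acid, whose recrystallisation also strips residual neutral wax.

Step 5
Reactants: 8 pentacosanoic acid; 9 2-phenylethanol
Product: 10 2-phenylethyl pentacosanoate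
Conditions: 9 (1.5 equiv), TsOH·H2O (0.05 equiv), toluene, reflux, Dean–Stark trap; aq. NaHCO3 wash; recrystallisation from acetone/EtOH
Reagents that add atoms: none
Why: Fischer esterification with azeotropic removal of water should drive the equilibrium between the unhindered acid and the primary alcohol fully to the ester, the phenyl ring and the alkyl chain being inert to catalytic TsOH and no stereocentre being involved.

Compound list
1 | azelaic acid (nonanedioic acid) | OC(=O)CCCCCCCC(=O)O | starting material
2 | dimethyl azelate | COC(=O)CCCCCCCC(=O)OC | intermediate
3 | potassium methyl azelate (potassium 9-methoxy-9-oxononanoate) | COC(=O)CCCCCCCC(=O)[O-].[K+] | intermediate (not isolated)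
4 | methyl hydrogen azelate (9-methoxy-9-oxononanoic acid) | COC(=O)CCCCCCCC(=O)O | intermediate
5 | stearic acid (octadecanoic acid) | CCCCCCCCCCCCCCCCCC(=O)O | starting material
6 | methyl pentacosanoate | CCCCCCCCCCCCCCCCCCCCCCCCC(=O)OC | intermediate
7 | potassium pentacosanoate | CCCCCCCCCCCCCCCCCCCCCCCCC(=O)[O-].[K+] | intermediate (not isolated)
8 | pentacosanoic acid | CCCCCCCCCCCCCCCCCCCCCCCCC(=O)O | intermediate
9 | 2-phenylethanol | OCCc1ccccc1 | starting material
10 | 2-phenylethyl pentacosanoate | CCCCCCCCCCCCCCCCCCCCCCCCC(=O)OCCc1ccccc1 | target

Total step count: 5
Longest linear sequence: 5 steps (1 → 2 → 4 → 6 → 8 → 10)

Steps most likely to fail

Step 3 (crossed Kolbe electrolysis). The waxy products may coat the anode, so that the anode potential drifts and two-electron oxidation to methyl ethers, alkenes and mixed esters takes over. The statistical homo-coupling may also leave too little cross-product for clean isolation. The fallback builds the same chain by an organometallic alkyl–alkyl coupling, cut one bond further along at C7–C8. It sets out from stearic acid 5, which LiAlH4 in THF should reduce to octadecan-1-ol F1. Aqueous 48% HBr with H2SO4 at reflux should turn this into 1-bromooctadecane F2, and magnesium turnings in THF should give octadecylmagnesium bromide F3. Slow addition of F3 to commercial methyl 7-bromoheptanoate (COC(=O)CCCCCCBr) in THF/NMP at −10 to 0 °C with catalytic Li2CuCl4 is a Kochi-type coupling in which the ester survives at low temperature. It should deliver methyl pentacosanoate 6, where the route is rejoined.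

Step 2 (partial saponification). The second ester group is remote from the first carboxylate and may be hydrolysed almost as fast, so that over-hydrolysis to the diacid and unreacted diester erode the return of half-ester. The fallback replaces the kinetic partial hydrolysis by a thermodynamic ester–acid redistribution. It sets out from dimethyl azelate 2, which is heated with one equivalent of azelaic acid 1 and catalytic conc. aq. HCl in n-Bu2O at 150–160 °C and then at 120 °C. The trace of water shuttles methanol between the carboxyl groups, so diacid and diester should comproportionate to a mixture rich in the half-ester, and the two unwanted components of the partial hydrolysis become the feed. Cooling and filtration remove 1, extraction into aq. NaHCO3 separates the acid from neutral 2, and acidification and distillation should give methyl hydrogen azelate 4, where the route is rejoined.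

Step 5 (acid-catalysed esterification). The equilibrium may stall if water removal is inefficient for the waxy, sparingly soluble acid, and the acid catalyst may promote ether formation or dehydration of the alcohol at reflux. The fallback is an irreversible acylation through the acid chloride. It sets out from pentacosanoic acid 8, which oxalyl chloride with catalytic DMF in warm toluene should convert into pentacosanoyl chloride F4. After evaporation, F4 is treated with 2-phenylethanol 9 and pyridine in CH2Cl2 at 0 °C to room temperature, which should give 2-phenylethyl pentacosanoate 10, the end of the route.

Further compounds
F1 | step 3 | octadecan-1-ol | CCCCCCCCCCCCCCCCCCO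
F2 | step 3 | 1-bromooctadecane | CCCCCCCCCCCCCCCCCCBr
F3 | step 3 | octadecylmagnesium bromide | CCCCCCCCCCCCCCCCCC[Mg]Br
F0 | step 2 | none | none
F4 | step 5 | pentacosanoyl chloride | CCCCCCCCCCCCCCCCCCCCCCCCC(=O)Cl
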